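## Structural features

Galbinic acid is a depsidone: rings A and B are joined by a diaryl ether (B5–O–A6) and by an ester (A1–C(=O)–O–B6), which together close a seven-membered dioxepinone ring. Ring A is a haematommate unit (A2 methyl, A3 hydrogen, A4 hydroxyl, A5 formyl) whose phenol and aldehyde are hydrogen-bonded. Ring B is hexasubstituted: B1 acetoxymethyl, B2 hydroxyl, B3 lactone carbonyl, B4 lactol carbon, B5 ether oxygen, B6 ester oxygen, with a γ-lactone (3-hydroxyphthalide) fused at B3–B4. The only stereocentre is the lactol carbon on B4, which is (S) (ring oxygen > hydroxyl > B4 > H). It has no stereogenic neighbour and, as the hemiacetal of a 2-formylbenzoic acid, can epimerise by ring–chain tautomerism. Fragile groups are the aryl ester of the seven-membered ring, the B1 benzylic acetate (two oxygen-bearing ortho carbons, easy ionisation), the salicylaldehyde unit and the lactol. The real difficulty is the contiguous hexasubstitution of ring B with three differentiated oxygens and the tetra-ortho-substituted diaryl ether; the stereocentre is hard only because it is labile. The key step uses the fact that B2, B5 and B6 carry oxygen (B2 para to B5) and B3–B4 carry the lactone: B5, B6, B1 and B2 map onto a squarate-derived cyclobutenone, and B3, B4 and the lactone onto a butenolide.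

## Logic of the disconnections

**23 to 22.** The C–OH bond at the B4 lactol carbon is cut back to C–H. The hemiacetal would not survive the base, Lewis acid and acylation chemistry of the assembly, whereas the phthalide methylene is inert. This makes 22 achiral and every earlier step free of stereochemical concern. The forward oxidation must tell two enantiotopic hydrogens apart, prefer this methylene to the B1 methylene, the ring A methyl and the formyl C–H, stop at the hemiacetal, and be worked up cold and neutral.

**22 to 20 (through 21).** The ester bond between the A1 carbonyl and the B6 oxygen is cut. Once the diaryl ether holds acid and phenol together, the seven-membered lactone is the natural closure. The gain is an open seco acid with no medium ring. The forward step must activate a di-ortho-substituted benzoic acid in the presence of three other hydroxyls, of which only the one on B6 can reach it.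

**20 to 19 to 18.** The acetyl–oxygen bond at B1 and four O–alkyl bonds (benzyl ester, A4 methyl ether, B6 isopropyl ether, acetal ether on the B1 oxygen) are cut. The acetate cannot pass the organometallic and Lewis acid steps, so it goes on afterwards. The four alkyl groups are chosen so that one Lewis acid removes them all. The gain is that 18 is robust and fully differentiated. The demands are that the Lewis acid spares the diaryl ether and lactone, and that acetylation finds the benzylic oxygen among three phenols and an acid.

**18 to 13 + 17.** The O–A6 bond of the diaryl ether is cut. A6 lies between a formyl and an ester group and is ideal for addition–elimination when it bears fluorine; the fully substituted, electron-rich ring B can only be the nucleophile. This gives two fragments of similar size. The forward step must arylate the B5 oxygen and not the B2 oxygen, at a congested carbon.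

**17 to 16 to 15 to 14.** The A1–carboxyl carbon bond, the C–Br bond and the A4 carbon–methoxy bond are cut in turn. A symmetrical 2,6-difluorobenzaldehyde already has fluorine, formyl and methyl in place, so no phenol has to be turned into a fluoride. The demands are mono-substitution by methoxide, bromination para to the methoxy group, and carbonylation without loss of the activated fluorine.

**13 to 10 (through 12 and 11).** The B2–B3 bond is cut and the bond between the carbons that become B2 and B5 is restored, which contracts ring B to a cyclobutenone carrying a butenolide. A para-dioxygenated benzene fused to a lactone is the retron of the hydroxycyclobutenone ring expansion. The gain is the largest of the route: a hexasubstituted arene becomes a four-membered ring with all six substituents already placed. The forward step needs heat, outward rotation of the hydroxyl, exclusion of air, and a precursor of the correct regiochemistry.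

**10 to 5 + 7 (through 9 and 8).** The bond between the carbinol carbon and butenolide C4 is cut. Addition of an alkenyl nucleophile to the ketone-like carbonyl of an alkoxy-alkyl cyclobutenedione (the one next to the alkoxy-bearing carbon) gives exactly this pattern. A β-metalated butenolide is not a credible reagent (acidic γ-hydrogens, electrophilic lactone), so the lactone is masked as an aromatic silyloxyfuran. Unmasking must be buffered and complete before heating, because a furan would offer a second site for ring closure.

**7 to 6.** The O–Si bond is cut; silyl dienol ether formation on a butenolide is routine.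

**5 to 1 + 2 (through 4 and 3).** The bond between the ring carbon (future B1) and its CH2 is cut. A hydroxymethyl anion equivalent adds to the squarate ester and acid-mediated loss of alcohol gives the dione. The oxygen on the carbanion cannot be silylated, because an α-silyloxy carbanion moves silicon from oxygen to carbon (retro-Brook); an acetal ether is used instead.

## Other disconnections considered

In this section ring positions are written out in words and the labels A1 to A7 denote compounds.

**Alternative 1:** The cut removes the lactone methylene (the bonds from position 4 of ring B to CH2 and from CH2 to oxygen). It leads back to the depsidone carboxylic acid A2, with hydrogen at position 4 of ring B and methyl ethers on both phenols.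
- Forward key step: a divalent palladium carboxylate catalyst is directed by the carboxylate to the only ortho C–H bond, the palladacycle is alkylated by a dihalomethane, and the carboxylate displaces the second halide to give the phthalide A1.
- In its favour: the site of C–C bond formation is unambiguous, the one-carbon unit arrives late, and ring B of A2 has one carbon substituent fewer than 13. On regiochemical certainty of the key step it is the equal of the chosen plan, and it is better in needing no organotin reagent.
- Against it here: A2 still has a pentasubstituted ring B with three differentiated oxygens, to be made by stepwise aromatic substitution and joined to ring A by the same hindered ether formation and lactonisation. The C–H step runs hot with base and halide, which threatens the benzylic acetate, the aryl ester and the formyl group, and the C–H bond sits between the carboxylate and a bulky aryloxy group. Two methyl ethers must be cleaved afterwards.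
- Comparison: both plans arrive at a phthalide of the type of 22 and face the same final oxidation, so neither gains on structure. Mechanistically it is a directed metalation on a finished depsidone against a pericyclic ring synthesis on a small precursor. On step economy the chosen plan makes ring B with all six substituents in four steps (steps 1 to 4), which a route to A2 is unlikely to match.

**Alternative 2:** The cut is the ether bond to position 6 of ring A, made at the oxidation level of a cyclohexane-1,3-dione. The precursor A4 is the ring B aryl ester of 2-methyl-4,6-dioxocyclohexanecarboxylic acid with a free hydroxyl at position 5 of ring B.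
- Forward key step: acid-catalysed condensation of that hydroxyl with the nearer ring carbonyl gives the vinylogous ester A3 and closes the seven-membered ring. Dehydrogenation then gives the aromatic depsidone A5, which still lacks the formyl group.
- In its favour: the congested ether is made by condensation and not by substitution at a hindered arene, and ring A comes from simple acyclic esters without a fluoroarene. On both points it is better than the chosen plan.
- Against it here: the β-keto aryl ester in A4 is prone to ketene loss and decarboxylation. The aromatisation needs an oxidant in the presence of an electron-rich ring B and a benzylic acetate. The formyl group must then be placed between two oxygens on ring A, with the other free position competing.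
- Comparison: on structure it leaves ring B and the lactol unsolved, as the chosen plan would without its key step. Mechanistically it trades one substitution for a condensation plus two redox-level adjustments. On step economy it needs at least three more steps after ring closure (aromatise, formylate, demethylate), whereas ring A arrives complete in 17.

**Alternative 3:** The cut takes ring A apart at two bonds (ring A positions 1–6 and 2–3). The precursor A7 carries a but-2-ynoate on the position 6 oxygen of ring B and a 3-silyloxycyclohexa-1,3-dienyl ether on the position 5 oxygen.
- Forward key step: intramolecular Diels–Alder addition of the ynoate to the diene, then retro-Diels–Alder loss of the two-carbon bridge, gives A6 with ring A and the seven-membered lactone formed together.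
- In its favour: the tether fixes the regiochemistry, no metal is needed, and three ring bonds form in one operation. In bonds formed per step it is better than the ether formation plus lactonisation of the chosen plan.
- Against it here: the tether is an aryl ester and an enol ether that must fold into a seven-membered ring in the transition state, so high temperature is likely, at which the benzylic acetate and the silyl dienol ether are at risk. Making A7 means building a 3-aryloxycyclohexenone on a hindered phenol and enolising it regioselectively beside an acetate and a lactone. The formyl group is still missing and has to be introduced between two oxygens.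
- Comparison: on structure it solves ring A elegantly but leaves ring B, where the chosen plan is strongest. Mechanistically both are pericyclic and need no reagent control of regiochemistry, so they are equals there. On step economy the cycloaddition saves one step at the depsidone stage but loses it again to late formylation and deprotection.

Key step: step 4

Remark (assumption on the chemistry): the hemiacetal of 23 is taken to hold its configuration when it is formed and isolated below 0 °C in neutral, non-basic, aprotic media; base or water above about pH 4 would open it to the formyl carboxylate and racemise it.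

Remark: 2, 6 and 14 are taken as catalogue compounds.

## Route

Step 1
Reactants: 1 diisopropyl squarate; 2 tributyl[(methoxymethoxy)methyl]stannane
Product: 5 3-isopropoxy-4-[(methoxymethoxy)methyl]cyclobut-3-ene-1,2-dione, via (methoxymethoxy)methyllithium 3 (not isolated), via squarate 1,2-adduct 4 (not isolated)
Conditions: 2, n-BuLi, THF, −78 °C; then 1, −78 °C; then (CF3CO)2O, −78 °C; aq. NH4Cl
Reagents that add atoms: water, O (oxygen of the new carbonyl, delivered on work-up)
Why: Tin–lithium exchange gives the α-alkoxymethyllithium 3, which adds 1,2 to one carbonyl of 1; trifluoroacetylation of the alkoxide of 4 triggers ionisation, and hydrolysis of the vinylogous oxocarbenium ion expels propan-2-ol (organolithium addition and acid-mediated rearrangement of squarate esters). The acetal ether is used because an α-silyloxymethyllithium would undergo retro-Brook migration of silicon from oxygen to carbon.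

Step 2
Reactants: 6 4-bromofuran-2(5H)-one
Product: 7 4-bromo-2-(triisopropylsilyloxy)furan
Conditions: i-Pr3SiOTf, Et3N, CH2Cl2, 0 °C
Reagents that add atoms: triisopropylsilyl triflate, CC(C)[Si](C(C)C)(C(C)C)OS(=O)(=O)C(F)(F)F
Why: γ-Deprotonation and O-silylation give the aromatic 2-silyloxyfuran (silyl dienol ether formation), which masks the lactone carbonyl and the acidic γ-hydrogens so that C4 can be metalated; the bulky silyl group resists attack by the alkyllithium.

Step 3
Reactants: 7 4-bromo-2-(triisopropylsilyloxy)furan; 5 3-isopropoxy-4-[(methoxymethoxy)methyl]cyclobut-3-ene-1,2-dione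
Product: 10 racemic 4-hydroxy-3-isopropoxy-2-[(methoxymethoxy)methyl]-4-(5-oxo-2,5-dihydrofuran-3-yl)cyclobut-2-en-1-one, via lithiofuran 8 (not isolated), via silyloxyfuran adduct 9 (not isolated)
Conditions: 7, n-BuLi, THF, −78 °C; then 5, −78 °C; AcOH, then Bu4NF, THF, −78 → 0 °C
Reagents that add atoms: none
Why: Bromine–lithium exchange gives the β-furyllithium 8, which adds to the more electrophilic, ketone-like carbonyl of 5 (the one next to the isopropoxy-bearing carbon; the other is a vinylogous ester), the usual regiochemistry for alkoxy-alkyl cyclobutenediones. Buffered fluoride then cleaves the silyl ether of 9 and protonation at the furan α-carbon gives the conjugated butenolide without exposing the hydroxycyclobutenone to strong acid or base. The carbinol centre forms racemic and is destroyed in step 4.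

Step 4
Reactants: 10 racemic 4-hydroxy-3-isopropoxy-2-[(methoxymethoxy)methyl]-4-(5-oxo-2,5-dihydrofuran-3-yl)cyclobut-2-en-1-one
Product: 13 4,7-dihydroxy-5-isopropoxy-6-[(methoxymethoxy)methyl]-2-benzofuran-1(3H)-one, via dienylketene 11 (not isolated), via cyclohexadienone 12 (not isolated)
Conditions: toluene (degassed, 0.02 M), 110 °C, argon
Reagents that add atoms: none
Why: Heating opens the cyclobutenone by conrotatory 4π cleavage of the bond between the carbonyl carbon and the carbinol carbon and gives the dienylketene 11. The hydroxyl, the better donor, rotates outward, so the butenolide ends up cis to the ketene. A disrotatory 6π electrocyclisation then joins the ketene carbon (future B2) to the butenolide α-carbon (future B3) and closes the six-membered carbocycle as the cyclohexadienone 12. Enolisation of 12, whose B3 hydrogen is α to both the ketone and the lactone carbonyl, gives the hydroquinone 13. The closest known reaction type is the Moore rearrangement of 4-alkenyl-4-hydroxycyclobutenones to hydroquinones. No stereocentre survives, since the carbinol centre of 10 and the B3 centre of 12 both become sp2. The substitution pattern needs no selectivity here because it was fixed by the site of addition in step 3: the four ring carbons of 10 become B5, B6, B1 and B2, and the butenolide supplies B3, B4 and the lactone. The step needs the ketene to cyclise faster than the enol hydroxyl can trap it, which outward rotation secures, and it needs air kept out so that 13 is not oxidised to the quinone.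

Step 5
Reactants: 14 2,6-difluoro-4-methylbenzaldehyde
Product: 15 2-fluoro-6-methoxy-4-methylbenzaldehyde
Conditions: NaOMe (1.05 equiv), MeOH, 0 °C → rt
Reagents that add atoms: sodium methoxide, C[O-].[Na+]
Why: Nucleophilic aromatic substitution (addition–elimination) at a fluorine ortho to the formyl group; the methoxy group introduced deactivates the ring, so the second fluorine should be kept.

Step 6
Reactants: 15 2-fluoro-6-methoxy-4-methylbenzaldehyde
Product: 16 3-bromo-2-fluoro-6-methoxy-4-methylbenzaldehyde
Conditions: NBS, MeCN, rt
Reagents that add atoms: N-bromosuccinimide, O=C1CCC(=O)N1Br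
Why: Electrophilic aromatic bromination; the methoxy group directs para to C3, which is also ortho to fluorine and methyl and meta to the formyl group, whereas C5 is crowded between methoxy and methyl.

Step 7
Reactants: 16 3-bromo-2-fluoro-6-methoxy-4-methylbenzaldehyde
Product: 17 benzyl 2-fluoro-3-formyl-4-methoxy-6-methylbenzoate
Conditions: Pd(OAc)2 (cat.), Xantphos (cat.), CO (1 atm), BnOH (1.5 equiv), Et3N, toluene, 80 °C
Reagents that add atoms: carbon monoxide, [C-]#[O+]; benzyl alcohol, OCc1ccccc1
Why: Palladium-catalysed alkoxycarbonylation: zerovalent palladium formed from Pd(OAc)2 inserts into the C–Br bond, CO insertion gives the acylpalladium species and benzyl alcohol releases the ester. Toluene, a tertiary amine and a small excess of alcohol are chosen so that the alcohol does not displace the now doubly activated fluorine.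

Step 8
Reactants: 13 4,7-dihydroxy-5-isopropoxy-6-[(methoxymethoxy)methyl]-2-benzofuran-1(3H)-one; 17 benzyl 2-fluoro-3-formyl-4-methoxy-6-methylbenzoate
Product: 18 benzyl 3-formyl-2-({7-hydroxy-5-isopropoxy-6-[(methoxymethoxy)methyl]-1-oxo-1,3-dihydro-2-benzofuran-4-yl}oxy)-4-methoxy-6-methylbenzoate
Conditions: 13, NaN(SiMe3)2 (2.05 equiv), THF/DMF (degassed), −40 °C; then 17 (1.0 equiv), −40 → 0 °C; AcOH
Reagents that add atoms: none
Why: Nucleophilic aromatic substitution at a fluorine flanked by formyl and ester groups. In the dianion of 13 the B5 oxide is the more basic and more nucleophilic site, whereas the B2 oxide is a sodium-chelated vinylogous carboxylate conjugated with the lactone carbonyl, so arylation should take place at B5; the amide base is consumed before 17 is added.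

Step 9
Reactants: 18 benzyl 3-formyl-2-({7-hydroxy-5-isopropoxy-6-[(methoxymethoxy)methyl]-1-oxo-1,3-dihydro-2-benzofuran-4-yl}oxy)-4-methoxy-6-methylbenzoate
Product: 19 2-{[5,7-dihydroxy-6-(hydroxymethyl)-1-oxo-1,3-dihydro-2-benzofuran-4-yl]oxy}-3-formyl-4-hydroxy-6-methylbenzoic acid
Conditions: BCl3 (excess), CH2Cl2, −78 → 0 °C; then H2O
Reagents that add atoms: none
Why: Lewis acid dealkylation: BCl3 cleaves the benzyl ester, the isopropyl ether, the methyl ether ortho to the formyl group (chelation-assisted) and the acetal ether, and leaves diaryl ether, lactone and aldehyde intact. Ring B has no free position, so no arene scavenger is added that could capture a B1 benzylic cation.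

Step 10
Reactants: 19 2-{[5,7-dihydroxy-6-(hydroxymethyl)-1-oxo-1,3-dihydro-2-benzofuran-4-yl]oxy}-3-formyl-4-hydroxy-6-methylbenzoic acid
Product: 20 2-{[6-(acetoxymethyl)-5,7-dihydroxy-1-oxo-1,3-dihydro-2-benzofuran-4-yl]oxy}-3-formyl-4-hydroxy-6-methylbenzoic acid
Conditions: AcOH, 60 °C
Reagents that add atoms: acetic acid, CC(=O)O
Why: Solvolytic esterification of an ortho-hydroxybenzyl alcohol in acetic acid (through the stabilised benzylic cation or ortho-quinone methide) acetylates only the benzylic oxygen; phenols and the carboxylic acid are not acylated, and any benzylic chloride carried over from step 9 converges on the same acetate.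

Step 11
Reactants: 20 2-{[6-(acetoxymethyl)-5,7-dihydroxy-1-oxo-1,3-dihydro-2-benzofuran-4-yl]oxy}-3-formyl-4-hydroxy-6-methylbenzoic acid
Product: 22 deoxy-galbinic acid (the depsidone with a phthalide CH2 at B4), via O-acylisourea 21 (not isolated)
Conditions: i-PrN=C=N-i-Pr, CH2Cl2/THF (high dilution), 0 °C → rt
Reagents that add atoms: none
Why: Carbodiimide lactonisation: the O-acylisourea 21 is attacked by the B6 hydroxyl, the only phenol held within reach by the diaryl ether, and the seven-membered depsidone ring closes; the B2 and A4 phenols are chelated and remote.

Step 12
Reactants: 22 deoxy-galbinic acid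
Product: 23 galbinic acid, (S) at the lactol carbon
Conditions: Mn(OTf)2(L*) (2 mol%; L* = one enantiomer of N,N'-bis[(5-triisopropylsilylpyridin-2-yl)methyl]-2,2'-bipyrrolidine), aq. H2O2 (1.2 equiv, slow addition), 2,2-dimethylbutanoic acid, (CF3)2CHOH, −35 °C; cold neutral work-up
Reagents that add atoms: hydrogen peroxide, OO
Why: Proposed new method: an electrophilic manganese-oxo carboxylate species formed from the chiral divalent manganese complex and H2O2 abstracts one of the two enantiotopic hydrogens of the lactone O–CH2 on B4 and returns hydroxyl to the same face (hydrogen abstraction and oxygen rebound with retention); the closest known reaction types are manganese-catalysed enantioselective hydroxylation of benzylic methylenes with H2O2 in fluorinated alcohols and manganese-salen oxidation of cyclic benzylic ethers to lactols. The ligand enantiomer is chosen so that the pro-R hydrogen is replaced, which gives the (S)-hemiacetal. The ring-locked B4 C–H bonds are aligned with the arene and the lactone oxygen, the B1 methylene is shielded by two ortho substituents and the ring A methyl is primary, and the hydrogen-bonding solvent should protect the hemiacetal C–H from over-oxidation.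

## Compound list

1 | diisopropyl squarate (3,4-diisopropoxycyclobut-3-ene-1,2-dione) | CC(C)OC1=C(OC(C)C)C(=O)C1=O | starting material
2 | tributyl[(methoxymethoxy)methyl]stannane | CCCC[Sn](CCCC)(CCCC)COCOC | starting material
3 | (methoxymethoxy)methyllithium | [Li]COCOC | intermediate
4 | racemic 4-hydroxy-2,3-diisopropoxy-4-[(methoxymethoxy)methyl]cyclobut-2-en-1-one (lithium alkoxide, then trifluoroacetate, in the flask) | CC(C)OC1=C(OC(C)C)C(O)(COCOC)C1=O | intermediate
5 | 3-isopropoxy-4-[(methoxymethoxy)methyl]cyclobut-3-ene-1,2-dione | CC(C)OC1=C(COCOC)C(=O)C1=O | intermediate
6 | 4-bromofuran-2(5H)-one | BrC1=CC(=O)OC1 | starting material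
7 | 4-bromo-2-(triisopropylsilyloxy)furan | CC(C)[Si](Oc1cc(Br)co1)(C(C)C)C(C)C | intermediate
8 | 4-lithio-2-(triisopropylsilyloxy)furan | [Li]c1coc(O[Si](C(C)C)(C(C)C)C(C)C)c1 | intermediate
9 | racemic 4-hydroxy-3-isopropoxy-2-[(methoxymethoxy)methyl]-4-[5-(triisopropylsilyloxy)furan-3-yl]cyclobut-2-en-1-one | CC(C)OC1=C(COCOC)C(=O)C1(O)c1coc(O[Si](C(C)C)(C(C)C)C(C)C)c1 | intermediate
10 | racemic 4-hydroxy-3-isopropoxy-2-[(methoxymethoxy)methyl]-4-(5-oxo-2,5-dihydrofuran-3-yl)cyclobut-2-en-1-one | CC(C)OC1=C(COCOC)C(=O)C1(O)C1=CC(=O)OC1 | intermediate
11 | 4-hydroxy-3-isopropoxy-2-[(methoxymethoxy)methyl]-4-(5-oxo-2,5-dihydrofuran-3-yl)buta-1,3-dien-1-one (dienylketene, butenolide cis to the ketenyl carbon) | O=C=C(COCOC)/C(OC(C)C)=C(/O)C1=CC(=O)OC1 | intermediate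
12 | racemic 4-hydroxy-5-isopropoxy-6-[(methoxymethoxy)methyl]-3,7a-dihydro-2-benzofuran-1,7-dione | O=C1C(COCOC)=C(OC(C)C)C(O)=C2COC(=O)C12 | intermediate
13 | 4,7-dihydroxy-5-isopropoxy-6-[(methoxymethoxy)methyl]-2-benzofuran-1(3H)-one | CC(C)Oc1c(COCOC)c(O)c2c(c1O)COC2=O | intermediate
14 | 2,6-difluoro-4-methylbenzaldehyde | Cc1cc(F)c(C=O)c(F)c1 | starting material
15 | 2-fluoro-6-methoxy-4-methylbenzaldehyde | COc1cc(C)cc(F)c1C=O | intermediate
16 | 3-bromo-2-fluoro-6-methoxy-4-methylbenzaldehyde | COc1cc(C)c(Br)c(F)c1C=O | intermediate
17 | benzyl 2-fluoro-3-formyl-4-methoxy-6-methylbenzoate | COc1cc(C)c(C(=O)OCc2ccccc2)c(F)c1C=O | intermediate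
18 | benzyl 3-formyl-2-({7-hydroxy-5-isopropoxy-6-[(methoxymethoxy)methyl]-1-oxo-1,3-dihydro-2-benzofuran-4-yl}oxy)-4-methoxy-6-methylbenzoate | COCOCc1c(O)c2c(c(Oc3c(C=O)c(OC)cc(C)c3C(=O)OCc4ccccc4)c1OC(C)C)COC2=O | intermediate
19 | 2-{[5,7-dihydroxy-6-(hydroxymethyl)-1-oxo-1,3-dihydro-2-benzofuran-4-yl]oxy}-3-formyl-4-hydroxy-6-methylbenzoic acid | OCc1c(O)c2c(c(Oc3c(C=O)c(O)cc(C)c3C(=O)O)c1O)COC2=O | intermediate
20 | 2-{[6-(acetoxymethyl)-5,7-dihydroxy-1-oxo-1,3-dihydro-2-benzofuran-4-yl]oxy}-3-formyl-4-hydroxy-6-methylbenzoic acid | CC(=O)OCc1c(O)c2c(c(Oc3c(C=O)c(O)cc(C)c3C(=O)O)c1O)COC2=O | intermediate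
21 | O-acyl-N,N'-diisopropylisourea of 20 | CC(=O)OCc1c(O)c2c(c(Oc3c(C=O)c(O)cc(C)c3C(=O)OC(=NC(C)C)NC(C)C)c1O)COC2=O | intermediate
22 | deoxy-galbinic acid (depsidone; A2 methyl, A4 hydroxyl, A5 formyl; B1 acetoxymethyl, B2 hydroxyl, γ-lactone with B3 carbonyl and B4 CH2) | CC(=O)OCc1c(O)c2c(c3c1OC(=O)c1c(C)cc(O)c(C=O)c1O3)COC2=O | intermediate
23 | galbinic acid, (S)-lactol | CC(=O)OCc1c(O)c2c(c3c1OC(=O)c1c(C)cc(O)c(C=O)c1O3)[C@@H](O)OC2=O | target

## Step count and least certain steps

Total: 12 steps. Longest linear sequence: 8 steps (steps 1, 3, 4, 8, 9, 10, 11, 12; the branches through steps 2 and 5–7 are equally long).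

**Step 12 (proposed new method).**
- What may go wrong: hydrogen abstraction at other sites (formyl C–H, B1 methylene, ring A methyl), oxidation of the free phenols, over-oxidation of the hemiacetal to the anhydride, poor discrimination between the enantiotopic hydrogens, and racemisation by ring–chain tautomerism during isolation.
- Fallback (known chemistry), setting out from 18 and returning at 23: the lactone of 18 is opened with NaOH (THF/H2O, 0 °C) to the sodium 2-(hydroxymethyl)benzoate F1. Its liberated benzylic alcohol, the only one in the molecule, is oxidised with MnO2, and acidification closes the formyl acid to the racemic lactol diaryl ether F2. BCl3 followed by aqueous work-up gives the racemic lactol seco acid F3, acetic acid gives its benzylic acetate F4, and the carbodiimide closes racemic galbinic acid F5. Preparative chromatography of F5 on a chiral stationary phase with a cold, neutral eluent delivers 23.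

**Step 4 (key step).**
- What may go wrong: inward rotation of the hydroxyl followed by capture of the ketene by that hydroxyl, slow closure onto the electron-poor, ring-constrained alkene, and air oxidation of the electron-rich hydroquinone.
- Fallback, setting out from 10 and returning at 13: the tertiary hydroxyl is silylated with N-(trimethylsilyl)imidazole to the silyl ether F6. On thermolysis F6 cannot divert the ketene to oxygen and should give the mono-silylated hydroquinone F7, which is less air-sensitive. Aqueous citric acid in THF then returns 13.

**Step 3.**
- What may go wrong: proton transfer or isomerisation of the lithiofuran before it adds, addition at the vinylogous ester carbonyl, rearrangement of the hydroxycyclobutenone during desilylation, and incomplete isomerisation to the conjugated butenolide.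
- Fallback, setting out from 6 (with 5) and returning at 10: halide exchange with NaI in acetone gives 4-iodofuran-2(5H)-one F8. Iodine–magnesium exchange with i-PrMgCl·LiCl at −78 °C gives the unmasked alkenylmagnesium reagent F9, which is added directly to 5. No silyl mask and no fluoride step are then needed.

**Step 8.**
- What may go wrong: arylation at the B2 oxygen or at both oxygens, electron-transfer oxidation of the dianion, and slow substitution at the doubly hindered carbon.
- Fallback, setting out from 13 and returning at 19: the non-chelated B5 hydroxyl is silylated selectively (TBSCl, imidazole) to the silyl ether F10. The chelated B2 hydroxyl is benzylated under Mitsunobu conditions (BnOH, PPh3, DIAD) to the benzyl ether F11. Buffered Bu4NF frees B5 and gives the mono-phenol F12, which is arylated with 17 (K2CO3, DMF) to the diaryl ether F13. BCl3 removes the extra benzyl ether together with the other groups and gives 19.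

**Step 9.**
- What may go wrong: ionisation of the doubly ortho-oxygenated B1 benzylic C–O bond with chloride incorporation or intermolecular alkylation, and incomplete cleavage of the non-chelated isopropyl ether.
- Fallback, setting out from 18 and returning at 20: the ionisation is accepted and driven to completion (excess BCl3, CH2Cl2, up to 25 °C). The benzylic chloride seco acid F14 is taken without purification into AgOAc in AcOH, which replaces chloride by acetate and gives 20 directly.

## Further compounds

F1 | step 12 | sodium 3-{[2-benzyloxycarbonyl-6-formyl-5-methoxy-3-methylphenyl]oxy}-6-hydroxy-2-(hydroxymethyl)-4-isopropoxy-5-[(methoxymethoxy)methyl]benzoate | COCOCc1c(O)c(C(=O)[O-])c(CO)c(Oc2c(C=O)c(OC)cc(C)c2C(=O)OCc2ccccc2)c1OC(C)C.[Na+]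
F2 | step 12 | racemic 3-hydroxy analogue of 18 (lactol diaryl ether) | COCOCc1c(O)c2c(c(Oc3c(C=O)c(OC)cc(C)c3C(=O)OCc4ccccc4)c1OC(C)C)C(O)OC2=O
F3 | step 12 | racemic 3-hydroxy analogue of 19 (lactol seco acid) | OCc1c(O)c2c(c(Oc3c(C=O)c(O)cc(C)c3C(=O)O)c1O)C(O)OC2=O
F4 | step 12 | racemic 3-hydroxy analogue of 20 (lactol seco acid acetate) | CC(=O)OCc1c(O)c2c(c(Oc3c(C=O)c(O)cc(C)c3C(=O)O)c1O)C(O)OC2=O
F5 | step 12 | racemic galbinic acid | CC(=O)OCc1c(O)c2c(c3c1OC(=O)c1c(C)cc(O)c(C=O)c1O3)C(O)OC2=O
F6 | step 4 | racemic trimethylsilyl ether of 10 | CC(C)OC1=C(COCOC)C(=O)C1(O[Si](C)(C)C)C1=CC(=O)OC1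
F7 | step 4 | 7-hydroxy-5-isopropoxy-6-[(methoxymethoxy)methyl]-4-(trimethylsilyloxy)-2-benzofuran-1(3H)-one | CC(C)Oc1c(COCOC)c(O)c2c(c1O[Si](C)(C)C)COC2=O
F8 | step 3 | 4-iodofuran-2(5H)-one | IC1=CC(=O)OC1
F9 | step 3 | (5-oxo-2,5-dihydrofuran-3-yl)magnesium chloride | Cl[Mg]C1=CC(=O)OC1
F10 | step 8 | 4-(tert-butyldimethylsilyloxy)-7-hydroxy-5-isopropoxy-6-[(methoxymethoxy)methyl]-2-benzofuran-1(3H)-one | CC(C)Oc1c(COCOC)c(O)c2c(c1O[Si](C)(C)C(C)(C)C)COC2=O
F11 | step 8 | 7-benzyloxy-4-(tert-butyldimethylsilyloxy)-5-isopropoxy-6-[(methoxymethoxy)methyl]-2-benzofuran-1(3H)-one | CC(C)Oc1c(COCOC)c(OCc3ccccc3)c2c(c1O[Si](C)(C)C(C)(C)C)COC2=O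
F12 | step 8 | 7-benzyloxy-4-hydroxy-5-isopropoxy-6-[(methoxymethoxy)methyl]-2-benzofuran-1(3H)-one | CC(C)Oc1c(COCOC)c(OCc3ccccc3)c2c(c1O)COC2=O
F13 | step 8 | B2 O-benzyl ether of 18 | COCOCc1c(OCc5ccccc5)c2c(c(Oc3c(C=O)c(OC)cc(C)c3C(=O)OCc4ccccc4)c1OC(C)C)COC2=O
F14 | step 9 | 2-{[6-(chloromethyl)-5,7-dihydroxy-1-oxo-1,3-dihydro-2-benzofuran-4-yl]oxy}-3-formyl-4-hydroxy-6-methylbenzoic acid | ClCc1c(O)c2c(c(Oc3c(C=O)c(O)cc(C)c3C(=O)O)c1O)COC2=O
A1 | alternative 1 | deoxy-galbinic acid dimethyl ether (phthalide depsidone) | CC(=O)OCc1c(OC)c2c(c3c1OC(=O)c1c(C)cc(OC)c(C=O)c1O3)COC2=O
A2 | alternative 1 | depsidone carboxylic acid with hydrogen at position 4 of ring B, dimethyl ether | CC(=O)OCc1c(OC)c(C(=O)O)cc2c1OC(=O)c1c(C)cc(OC)c(C=O)c1O2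
A3 | alternative 2 | tetrahydro-depsidone vinylogous ester (racemic mixture of diastereomers) | CC(=O)OCc1c(OC)c2c(c3c1OC(=O)C1C(C)CC(=O)C=C1O3)COC2=O
A4 | alternative 2 | ring B aryl 2-methyl-4,6-dioxocyclohexanecarboxylate with free hydroxyl at position 5 of ring B (racemic mixture of diastereomers) | CC(=O)OCc1c(OC)c2c(c(O)c1OC(=O)C1C(C)CC(=O)CC1=O)COC2=O
A5 | alternative 2 | aromatised depsidone lacking the formyl group, B-ring methyl ether | CC(=O)OCc1c(OC)c2c(c3c1OC(=O)c1c(C)cc(O)cc1O3)COC2=O
A6 | alternative 3 | depsidone lacking the formyl group, trimethylsilyl ether on ring A and methyl ether on ring B | CC(=O)OCc1c(OC)c2c(c3c1OC(=O)c1c(C)cc(O[Si](C)(C)C)cc1O3)COC2=O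
A7 | alternative 3 | tethered but-2-ynoate and 3-(trimethylsilyloxy)cyclohexa-1,3-dienyl ether of ring B | CC#CC(=O)Oc1c(COC(C)=O)c(OC)c2c(c1OC1=CC(O[Si](C)(C)C)=CCC1)COC2=O
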